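Readings and results are simulated from invented constants; noise was put on by code.

The pitfall in birch and elm is to scale the tallest column with the charge, when each product has a price in reagent.

| flask | substrate | reagent | remark | time |
|---|---|---|---|---|
| north | 0.020 M | 1.4 equiv | run made earlier |  |
| south-west | 0.020 M | 1.5 equiv | run made earlier |  |
| birch | 0.020 M | 1.00 equiv |  | 2.5 h |
| elm | 0.020 M | 2.00 equiv |  | 2.5 h |

| run | time / min | intermediate C / % | substrate / % | target / % | intermediate D / % |
|---|---|---|---|---|---|
| north | 20.0 | 17.9 | 46.6 | 6.5 | 6.1 |
| north | 40.0 | 24.3 | 36.4 | 11.5 | 13.3 |
| north | 60.0 | 26.2 | 32.4 | 14.2 | 17.5 |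
| north | 80.0 | 28.8 | 27.7 | 17.6 | 20.4 |
| south-west | 10.0 | 9.8 | 50.7 | 1.3 | 2.3 |
| south-west | 25.0 | 22.7 | 40.7 | 6.0 | 9.6 |
| south-west | 50.0 | 27.2 | 30.6 | 12.4 | 17.2 |
| south-west | 80.0 | 32.6 | 25.6 | 17.5 | 21.5 |

(each reading ± 1 percentage point)

- which of these there is most of at the end, counted by the substrate in it, birch (intermediate D / target / substrate / intermediate C)
- which of these there is most of at the end, counted by the substrate in it, elm (intermediate D / target / substrate / intermediate C)
- final amount of the leader among these, as a percentage of the substrate charged, in birch
- final amount of the leader among these, as a percentage of the substrate charged, in elm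

In the north run, intermediate C plus intermediate D stands to target at 3.69 after 20.0 min and 2.80 after 80.0 min. So I read target as the branch that gets by on less as [reagent] falls, and I price target at one equivalent and intermediates C and D at two.

The last north reading then gives a mean of 1.74 equivalents. If birch spends its whole charge, which makes reagent the limiting reagent, that leaves 42.5% of the substrate.

The weak link is that this mean includes the start of the north run, charged at 1.4 equiv, while birch is charged with less, 1.00 equiv. So I reforge it from the gains between 40.0 min and 80.0 min alone, scatter and all. The reagent cost per turnover, the equivalents spent per substrate reaching intermediate C, intermediate D or target, is then 1.66. I therefore reckon that birch keeps 39.8% substrate, and I commit to substrate as its leader.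

By this cost, elm's reagent pays for 1.21 substrate charges, more than the flask holds, so I turn to how the products share out. In the south-west run, intermediate C read 45.5% of the products after 80.0 min, a reading with its scatter, and I commit to intermediate C near that for elm.

The forecast prices intermediate C at one equivalent and intermediate D and target at two, where I differ, and it judges that “reagent is becoming short”. It gives intermediate C at 37% in birch and target at 45% in elm.

In birch, the leader at 2.5 h is substrate, at 37.7%.

In elm, the leader at 2.5 h is intermediate C, at 44.1%.

    intermediate C ⇌ intermediate D (K = 0.700, k = 7.80 × 10⁻⁴ s⁻¹)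
    intermediate B → target (k = 5.50 × 10⁻⁴ s⁻¹)
    reagent + intermediate B → intermediate C (k = 0.150 M⁻¹ s⁻¹)
    substrate + reagent ⇌ intermediate A (K = 28.0 M⁻¹, k = 0.740 M⁻¹ s⁻¹)
    substrate + reagent → intermediate B (k = 0.0330 M⁻¹ s⁻¹)

At the end of birch, reagent + intermediate B runs at 0.175 of the rate of intermediate B to target, slower. At the end of elm it runs at 1.73 of that rate, faster. Birch's products cost 1.58 equivalents against my 1.66, with 3.2% of its reagent left. A neighbour of elm charged with 0.500 equiv should keep 69.9% substrate by my cost, and it holds 64%.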